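**Plan**

1. Retrosynthesis: the two silyl groups and the aryl O–CH3 bond are cut last, then the benzene ring at aryl C1–C2 and C6–C5, which leaves ethynyl ketone 20 and 2-methoxyfuran 21.
2. Enabling feature: in the 2,5-dihydroxyphenyl ketone, aryl C2–C5 with their two para oxygens are the four carbons, ring oxygen and alkoxy oxygen of a 2-alkoxyfuran; aryl C1 (on the ketone carbon) and C6 are the two carbons of an ethynyl ketone.
3. Further cuts: ketone–alkyne bond (Weinreb amide), oxepine C6–side-chain bond (Negishi), C6 itself (dibromocarbene inserted between C5 and C7 of a dihydropyran), C7 and O1–C7 (hydroformylation of an allyl group, hemiacetal), C2–C3 (allylation).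
4. Forward order: quaternary C2, six-membered dihydropyran, ring expansion to the bromo-oxepine, side chain (made apart from 5-bromo-2-methylpent-2-ene and 4-coumaric acid), ynone, benzene ring, oxidative demethylation, desilylation.
5. Stereochemistry: C2 comes from (R)-malic acid by dioxolanone enolate alkylation with net retention; the side-chain alkene is set E by SeO2 oxidation and the cinnamate E comes with 4-coumaric acid.

Key step: step 15

Remarks: oxepine atoms are O1, C2 (quaternary), C3, C4, C5=C6, C7; aryl C1 carries the ketone. TMSE = 2-(trimethylsilyl)ethyl, TBS = tert-butyldimethylsilyl, "side chain" = (3E)-4-methyl-5-{[(2E)-3-(4-TBSO-phenyl)prop-2-enoyl]oxy}pent-3-en-1-yl on C6. The cycloaddition is written for the expected orientation (OMe ortho to the ketone); the other orientation would give the isomeric 4-methoxyphenol, which step 16 would convert into the same hydroquinone 25.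

**Route**

Step 1
Reactants: 1 (R)-malic acid
Product: 2 2-[(2R,4R)-2-tert-butyl-5-oxo-1,3-dioxolan-4-yl]acetic acid (cis)
Conditions: t-BuCHO, TsOH (cat.), H2SO4 (cat.), pentane, reflux, Dean–Stark; recrystallisation
Reagents that add atoms: pivalaldehyde, CC(C)(C)C=O
Why: Acid-catalysed acetalisation of the α-hydroxy acid under thermodynamic control leaves the malic stereocentre untouched and should place the acetal tert-butyl group cis to the side chain, the minor trans isomer being removed by crystallisation.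

Step 2
Reactants: 2 2-[(2R,4R)-2-tert-butyl-5-oxo-1,3-dioxolan-4-yl]acetic acid
Product: 3 2-[(2R,4R)-4-allyl-2-tert-butyl-5-oxo-1,3-dioxolan-4-yl]acetic acid (allyl trans to tert-butyl)
Conditions: LiN(SiMe3)2 (2.2 equiv), THF, −78 °C; allyl bromide, −78 → −20 °C; 1 M HCl
Reagents that add atoms: allyl bromide, C=CCBr
Why: Enolate alkylation with self-regeneration of the stereocentre: the dilithium enolate carboxylate is attacked on the face opposite the tert-butyl group, so allyl takes the place of H with net retention and the quaternary centre (later oxepine C2) is set R.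

Step 3
Reactants: 3 2-[(2R,4R)-4-allyl-2-tert-butyl-5-oxo-1,3-dioxolan-4-yl]acetic acid
Product: 4 (3R)-3-hydroxy-3-{[2-(trimethylsilyl)ethoxy]carbonyl}hex-5-enoic acid
Conditions: Me3SiCH2CH2OH (5 equiv), NaH (2.2 equiv), THF, 0 → 25 °C; 1 M HCl, 0 °C
Reagents that add atoms: 2-(trimethylsilyl)ethanol, C[Si](C)(C)CCO
Why: Alkoxide transesterification opens the dioxolanone and the hemiacetal alkoxide expels pivalaldehyde, while the arm stays a carboxylate that cannot undergo retro-aldol cleavage, so the quaternary centre is not at risk.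

Step 4
Reactants: 4 (3R)-3-hydroxy-3-{[2-(trimethylsilyl)ethoxy]carbonyl}hex-5-enoic acid
Product: 5 TMSE (2R)-2-hydroxy-2-{2-[methoxy(methyl)amino]-2-oxoethyl}pent-4-enoate
Conditions: MeNHOMe·HCl, EDC·HCl, HOBt (cat.), N-methylmorpholine, CH2Cl2, 0 → 25 °C
Reagents that add atoms: N,O-dimethylhydroxylamine hydrochloride, CNOC.Cl
Why: Carbodiimide amide coupling of the only free acid gives the Weinreb amide under near-neutral conditions that leave the tertiary alcohol and the hindered ester alone.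

Step 5
Reactants: 5 TMSE (2R)-2-hydroxy-2-{2-[methoxy(methyl)amino]-2-oxoethyl}pent-4-enoate
Product: 7 TMSE (2R)-6-hydroxy-2-{2-[methoxy(methyl)amino]-2-oxoethyl}oxane-2-carboxylate (both anomers), via open-chain hydroxy aldehyde 6 (not isolated)
Conditions: Rh(acac)(CO)2 (1 mol%), BIPHEPHOS (2 mol%), CO/H2 (1:1, 5 bar), THF, 60 °C
Reagents that add atoms: carbon monoxide, [C-]#[O+]
Why: Linear-selective rhodium/bisphosphite hydroformylation of the terminal alkene gives the δ-hydroxy aldehyde, which closes spontaneously to the six-membered lactol and so forms the O1–C7 bond without alkylating the tertiary alcohol (anomeric centre uncontrolled, removed in step 6).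

Step 6
Reactants: 7 TMSE (2R)-6-hydroxy-2-{2-[methoxy(methyl)amino]-2-oxoethyl}oxane-2-carboxylate
Product: 8 TMSE (2R)-2-{2-[methoxy(methyl)amino]-2-oxoethyl}-3,4-dihydro-2H-pyran-2-carboxylate
Conditions: MsCl, Et3N, CH2Cl2, −20 °C → reflux
Reagents that add atoms: none
Why: Sulfonylation of the anomeric hydroxyl and amine-mediated elimination through the oxocarbenium ion (the usual lactol-to-cyclic-enol-ether dehydration) should give the dihydropyran.

Step 7
Reactants: 8 TMSE (2R)-2-{2-[methoxy(methyl)amino]-2-oxoethyl}-3,4-dihydro-2H-pyran-2-carboxylate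
Product: 9 TMSE (3R)-7,7-dibromo-3-{2-[methoxy(methyl)amino]-2-oxoethyl}-2-oxabicyclo[4.1.0]heptane-3-carboxylate (cis-fused, both cyclopropane faces)
Conditions: CHBr3, 50% aq. NaOH, BnEt3NCl (cat.), CH2Cl2, 0 °C
Reagents that add atoms: bromoform, BrC(Br)Br
Why: Phase-transfer generation of dibromocarbene and its [2+1] cycloaddition to the electron-rich enol ether; the new ring-fusion stereocentres are uncontrolled and vanish in step 8, and the amide α-protons are too weakly acidic to be removed under these conditions.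

Step 8
Reactants: 9 TMSE (3R)-7,7-dibromo-3-{2-[methoxy(methyl)amino]-2-oxoethyl}-2-oxabicyclo[4.1.0]heptane-3-carboxylate
Product: 10 TMSE (2R)-6-bromo-7-methoxy-2-{2-[methoxy(methyl)amino]-2-oxoethyl}-2,3,4,7-tetrahydrooxepine-2-carboxylate (C7 epimers)
Conditions: AgOTf, 2,6-lutidine, MeOH/CH2Cl2, 0 → 25 °C
Reagents that add atoms: methanol, CO
Why: Silver-assisted loss of the endo bromide with disrotatory electrocyclic opening of the cyclopropane (known for dihalocyclopropanated cyclic enol ethers) gives the oxygen-stabilised allyl cation, which methanol captures at C7 to leave the C5=C6 vinyl bromide; the C7 epimers converge in step 9.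

Step 9
Reactants: 10 TMSE (2R)-6-bromo-7-methoxy-2-{2-[methoxy(methyl)amino]-2-oxoethyl}-2,3,4,7-tetrahydrooxepine-2-carboxylate
Product: 11 TMSE (2R)-6-bromo-2-{2-[methoxy(methyl)amino]-2-oxoethyl}-2,3,4,7-tetrahydrooxepine-2-carboxylate
Conditions: Et3SiH, Me3SiOTf (cat.), CH2Cl2, −78 → −40 °C
Reagents that add atoms: none
Why: Ionic hydrogenation: the Lewis acid regenerates the oxocarbenium ion and triethylsilane should deliver hydride to the acetal carbon, as in reductions of unsaturated glycosides, leaving the vinyl bromide untouched.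

Step 10
Reactants: 12 5-bromo-2-methylpent-2-ene
Product: 13 (2E)-5-bromo-2-methylpent-2-en-1-ol
Conditions: SeO2 (cat.), t-BuOOH, CH2Cl2, 0 → 25 °C
Reagents that add atoms: tert-butyl hydroperoxide, CC(C)(C)OO; selenium dioxide, O=[Se]=O
Why: Riley-type allylic oxidation (ene reaction, then [2,3]-sigmatropic shift) attacks the methyl group trans to the chain of a trisubstituted alkene, which sets the E-configured allylic alcohol.

Step 11
Reactants: 14 4-coumaric acid
Product: 16 (E)-3-[4-(tert-butyldimethylsilyloxy)phenyl]prop-2-enoic acid, via bis-silylated coumarate 15 (not isolated)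
Conditions: TBSCl (2.2 equiv), imidazole, DMF, 25 °C; then AcOH, THF/H2O, 25 °C
Reagents that add atoms: tert-butyldimethylsilyl chloride, CC(C)(C)[Si](C)(C)Cl
Why: Silylation of phenol and acid followed by selective hydrolysis of the much more labile silyl ester should leave the aryl silyl ether.

Step 12
Reactants: 13 (2E)-5-bromo-2-methylpent-2-en-1-ol; 16 (E)-3-[4-(tert-butyldimethylsilyloxy)phenyl]prop-2-enoic acid
Product: 17 (2E)-5-bromo-2-methylpent-2-en-1-yl (E)-3-[4-(tert-butyldimethylsilyloxy)phenyl]prop-2-enoate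
Conditions: DCC, DMAP (cat.), CH2Cl2, 0 → 25 °C
Reagents that add atoms: none
Why: Steglich esterification of the primary allylic alcohol, which involves neither alkene geometry nor the alkyl bromide.

Step 13
Reactants: 11 TMSE (2R)-6-bromo-2-{2-[methoxy(methyl)amino]-2-oxoethyl}-2,3,4,7-tetrahydrooxepine-2-carboxylate; 17 (2E)-5-bromo-2-methylpent-2-en-1-yl (E)-3-[4-(tert-butyldimethylsilyloxy)phenyl]prop-2-enoate
Product: 19 TMSE (2R)-6-(side chain)-2-{2-[methoxy(methyl)amino]-2-oxoethyl}-2,3,4,7-tetrahydrooxepine-2-carboxylate, via alkylzinc bromide 18 (not isolated)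
Conditions: 17, Zn dust (activated with BrCH2CH2Br and Me3SiCl), LiCl, THF, 50 °C; then 11, PdCl2(dppf) (5 mol%), THF, 50 °C
Reagents that add atoms: none
Why: LiCl-promoted zinc insertion into the primary alkyl bromide and Negishi sp3–sp2 coupling with the cyclic alkenyl bromide under zerovalent-palladium catalysis tolerate the esters, the amide and the silyl ether, and touch neither alkene geometry nor C2.

Step 14
Reactants: 19 TMSE (2R)-6-(side chain)-2-{2-[methoxy(methyl)amino]-2-oxoethyl}-2,3,4,7-tetrahydrooxepine-2-carboxylate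
Product: 20 TMSE (2R)-6-(side chain)-2-(2-oxobut-3-yn-1-yl)-2,3,4,7-tetrahydrooxepine-2-carboxylate
Conditions: HC≡CMgBr (4 equiv), THF, −20 → 0 °C; poured into cold 1 M HCl
Reagents that add atoms: ethynylmagnesium bromide, C#C[Mg]Br
Why: Weinreb ketone synthesis: the magnesium chelate of the tetrahedral adduct stops at the ketone stage and shields the future ynone from base until the acidic quench, which also protonates the released amine; the amide should react ahead of the hindered and the conjugated ester.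

Step 15
Reactants: 20 TMSE (2R)-6-(side chain)-2-(2-oxobut-3-yn-1-yl)-2,3,4,7-tetrahydrooxepine-2-carboxylate; 21 2-methoxyfuran
Product: 23 TMSE (2R)-6-(side chain)-2-[2-(5-hydroxy-2-methoxyphenyl)-2-oxoethyl]-2,3,4,7-tetrahydrooxepine-2-carboxylate, via 1-methoxy-7-oxanorbornadiene adduct 22 (not isolated)
Conditions: 21 (3 equiv), CH2Cl2, 0 → 25 °C
Reagents that add atoms: none
Why: The electron-rich furan (diene, C2 to C5) adds to the electron-poor terminal ynone in a normal-demand [4+2] cycloaddition, asynchronous to the point of a zwitterion, with furan C5 bonding to the ynone β-carbon and the methoxy-bearing C2 to the acyl-bearing carbon to give the 1-methoxy-7-oxanorbornadiene 22. Its bridging ketal C–O bond then ionises with help from the methoxy group and loss of the former furan C5 proton aromatises the ring, so the furan oxygen ends as the phenol para to OMe and OMe sits ortho to the ketone. The closest known reaction type is the Diels–Alder reaction of 2-alkoxyfurans with acetylenic ketones and esters, which gives 4-alkoxyphenols after opening of the oxygen bridge. The benzene ring closes by intermolecular [4+2] cycloaddition, both new C–C bonds (aryl C1–C2 and C6–C5) forming suprafacially on diene and dienophile, and no ring closes intramolecularly. The two bridgehead stereocentres of 22 are transient and vanish on aromatisation, and the remote quaternary C2 is untouched. The step needs chemoselectivity for the ynone over the cinnamate and the two trisubstituted alkenes, which the low-lying LUMO of the ynone secures, while the orientation need not be controlled because either regioisomer is a 4-methoxyphenol that step 16 converts into the same hydroquinone.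

Step 16
Reactants: 23 TMSE (2R)-6-(side chain)-2-[2-(5-hydroxy-2-methoxyphenyl)-2-oxoethyl]-2,3,4,7-tetrahydrooxepine-2-carboxylate
Product: 25 TMSE (2R)-6-(side chain)-2-[2-(2,5-dihydroxyphenyl)-2-oxoethyl]-2,3,4,7-tetrahydrooxepine-2-carboxylate, via acylquinone 24 (not isolated)
Conditions: PhI(OAc)2 (1.1 equiv), MeCN/H2O, 0 °C; then aq. Na2S2O4, 25 °C
Reagents that add atoms: water, O
Why: Oxidative demethylation of the 4-methoxyphenol by trivalent iodine (water adds para to the phenol oxygen and methanol is lost) gives the quinone, which dithionite reduces at once to the hydroquinone; silyl ethers, esters and alkenes should not be affected.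

Step 17
Reactants: 25 TMSE (2R)-6-(side chain)-2-[2-(2,5-dihydroxyphenyl)-2-oxoethyl]-2,3,4,7-tetrahydrooxepine-2-carboxylate
Product: 26 (2R)-2-[2-(2,5-dihydroxyphenyl)-2-oxoethyl]-6-[(3E)-5-{[(2E)-3-(4-hydroxyphenyl)prop-2-enoyl]oxy}-4-methylpent-3-en-1-yl]-2,3,4,7-tetrahydrooxepine-2-carboxylic acid (CNP0602535.1)
Conditions: (Me2N)3S+ Me3SiF2− (TASF, 4 equiv), DMF, 0 → 25 °C, argon; aq. NH4Cl
Reagents that add atoms: none
Why: Fluoride-induced desilylation cleaves the aryl silyl ether and fragments the 2-(trimethylsilyl)ethyl ester (ethylene and Me3SiF) in one operation; the anhydrous, weakly basic fluoride source and exclusion of air are chosen to spare the β-alkoxy ketone and the hydroquinone.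

**Compound list**

1 | (R)-malic acid | O[C@H](CC(=O)O)C(=O)O | starting material
2 | 2-[(2R,4R)-2-tert-butyl-5-oxo-1,3-dioxolan-4-yl]acetic acid | CC(C)(C)[C@@H]1O[C@H](CC(=O)O)C(=O)O1 | intermediate
3 | 2-[(2R,4R)-4-allyl-2-tert-butyl-5-oxo-1,3-dioxolan-4-yl]acetic acid | CC(C)(C)[C@@H]1O[C@](CC=C)(CC(=O)O)C(=O)O1 | intermediate
4 | (3R)-3-hydroxy-3-{[2-(trimethylsilyl)ethoxy]carbonyl}hex-5-enoic acid | OC(=O)C[C@](O)(CC=C)C(=O)OCC[Si](C)(C)C | intermediate
5 | 2-(trimethylsilyl)ethyl (2R)-2-hydroxy-2-{2-[methoxy(methyl)amino]-2-oxoethyl}pent-4-enoate | CON(C)C(=O)C[C@](O)(CC=C)C(=O)OCC[Si](C)(C)C | intermediate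
6 | 2-(trimethylsilyl)ethyl (2R)-2-hydroxy-2-{2-[methoxy(methyl)amino]-2-oxoethyl}-6-oxohexanoate | CON(C)C(=O)C[C@](O)(CCCC=O)C(=O)OCC[Si](C)(C)C | intermediate (not isolated)
7 | 2-(trimethylsilyl)ethyl (2R)-6-hydroxy-2-{2-[methoxy(methyl)amino]-2-oxoethyl}oxane-2-carboxylate (both anomers) | CON(C)C(=O)C[C@@]1(C(=O)OCC[Si](C)(C)C)CCCC(O)O1 | intermediate
8 | 2-(trimethylsilyl)ethyl (2R)-2-{2-[methoxy(methyl)amino]-2-oxoethyl}-3,4-dihydro-2H-pyran-2-carboxylate | CON(C)C(=O)C[C@@]1(C(=O)OCC[Si](C)(C)C)CCC=CO1 | intermediate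
9 | 2-(trimethylsilyl)ethyl (3R)-7,7-dibromo-3-{2-[methoxy(methyl)amino]-2-oxoethyl}-2-oxabicyclo[4.1.0]heptane-3-carboxylate (ring-fusion diastereomers) | CON(C)C(=O)C[C@@]1(C(=O)OCC[Si](C)(C)C)CCC2C(O1)C2(Br)Br | intermediate
10 | 2-(trimethylsilyl)ethyl (2R)-6-bromo-7-methoxy-2-{2-[methoxy(methyl)amino]-2-oxoethyl}-2,3,4,7-tetrahydrooxepine-2-carboxylate (C7 epimers) | CON(C)C(=O)C[C@@]1(C(=O)OCC[Si](C)(C)C)CCC=C(Br)C(OC)O1 | intermediate
11 | 2-(trimethylsilyl)ethyl (2R)-6-bromo-2-{2-[methoxy(methyl)amino]-2-oxoethyl}-2,3,4,7-tetrahydrooxepine-2-carboxylate | CON(C)C(=O)C[C@@]1(C(=O)OCC[Si](C)(C)C)CCC=C(Br)CO1 | intermediate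
12 | 5-bromo-2-methylpent-2-ene | CC(C)=CCCBr | starting material
13 | (2E)-5-bromo-2-methylpent-2-en-1-ol | C/C(=C\CCBr)CO | intermediate
14 | 4-coumaric acid | OC(=O)/C=C/c1ccc(O)cc1 | starting material
15 | tert-butyldimethylsilyl (E)-3-[4-(tert-butyldimethylsilyloxy)phenyl]prop-2-enoate | CC(C)(C)[Si](C)(C)OC(=O)/C=C/c1ccc(O[Si](C)(C)C(C)(C)C)cc1 | intermediate (not isolated)
16 | (E)-3-[4-(tert-butyldimethylsilyloxy)phenyl]prop-2-enoic acid | OC(=O)/C=C/c1ccc(O[Si](C)(C)C(C)(C)C)cc1 | intermediate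
17 | (2E)-5-bromo-2-methylpent-2-en-1-yl (E)-3-[4-(tert-butyldimethylsilyloxy)phenyl]prop-2-enoate | C/C(=C\CCBr)COC(=O)/C=C/c1ccc(O[Si](C)(C)C(C)(C)C)cc1 | intermediate
18 | [(3E)-5-{[(2E)-3-(4-TBSO-phenyl)prop-2-enoyl]oxy}-4-methylpent-3-en-1-yl]zinc bromide | C/C(=C\CC[Zn]Br)COC(=O)/C=C/c1ccc(O[Si](C)(C)C(C)(C)C)cc1 | intermediate (not isolated)
19 | 2-(trimethylsilyl)ethyl (2R)-6-[(3E)-5-{[(2E)-3-(4-TBSO-phenyl)prop-2-enoyl]oxy}-4-methylpent-3-en-1-yl]-2-{2-[methoxy(methyl)amino]-2-oxoethyl}-2,3,4,7-tetrahydrooxepine-2-carboxylate | C/C(=C\CCC1=CCC[C@@](CC(=O)N(C)OC)(C(=O)OCC[Si](C)(C)C)OC1)COC(=O)/C=C/c1ccc(O[Si](C)(C)C(C)(C)C)cc1 | intermediate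
20 | 2-(trimethylsilyl)ethyl (2R)-6-[(3E)-5-{[(2E)-3-(4-TBSO-phenyl)prop-2-enoyl]oxy}-4-methylpent-3-en-1-yl]-2-(2-oxobut-3-yn-1-yl)-2,3,4,7-tetrahydrooxepine-2-carboxylate | C/C(=C\CCC1=CCC[C@@](CC(=O)C#C)(C(=O)OCC[Si](C)(C)C)OC1)COC(=O)/C=C/c1ccc(O[Si](C)(C)C(C)(C)C)cc1 | intermediate (key-step precursor)
21 | 2-methoxyfuran | COc1ccco1 | starting material
22 | 1-methoxy-7-oxabicyclo[2.2.1]hepta-2,5-dien-2-yl ketone cycloadduct of 20 and 21 (bridgehead epimers) | C/C(=C\CCC1=CCC[C@@](CC(=O)C2=CC3C=CC2(OC)O3)(C(=O)OCC[Si](C)(C)C)OC1)COC(=O)/C=C/c1ccc(O[Si](C)(C)C(C)(C)C)cc1 | intermediate (not isolated)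
23 | 2-(trimethylsilyl)ethyl (2R)-6-[(3E)-5-{[(2E)-3-(4-TBSO-phenyl)prop-2-enoyl]oxy}-4-methylpent-3-en-1-yl]-2-[2-(5-hydroxy-2-methoxyphenyl)-2-oxoethyl]-2,3,4,7-tetrahydrooxepine-2-carboxylate | C/C(=C\CCC1=CCC[C@@](CC(=O)c2cc(O)ccc2OC)(C(=O)OCC[Si](C)(C)C)OC1)COC(=O)/C=C/c1ccc(O[Si](C)(C)C(C)(C)C)cc1 | intermediate (key-step product)
24 | 2-(trimethylsilyl)ethyl (2R)-6-[(3E)-5-{[(2E)-3-(4-TBSO-phenyl)prop-2-enoyl]oxy}-4-methylpent-3-en-1-yl]-2-[2-(3,6-dioxocyclohexa-1,4-dien-1-yl)-2-oxoethyl]-2,3,4,7-tetrahydrooxepine-2-carboxylate | C/C(=C\CCC1=CCC[C@@](CC(=O)C2=CC(=O)C=CC2=O)(C(=O)OCC[Si](C)(C)C)OC1)COC(=O)/C=C/c1ccc(O[Si](C)(C)C(C)(C)C)cc1 | intermediate (not isolated)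
25 | 2-(trimethylsilyl)ethyl (2R)-6-[(3E)-5-{[(2E)-3-(4-TBSO-phenyl)prop-2-enoyl]oxy}-4-methylpent-3-en-1-yl]-2-[2-(2,5-dihydroxyphenyl)-2-oxoethyl]-2,3,4,7-tetrahydrooxepine-2-carboxylate | C/C(=C\CCC1=CCC[C@@](CC(=O)c2cc(O)ccc2O)(C(=O)OCC[Si](C)(C)C)OC1)COC(=O)/C=C/c1ccc(O[Si](C)(C)C(C)(C)C)cc1 | intermediate
26 | (2R)-2-[2-(2,5-dihydroxyphenyl)-2-oxoethyl]-6-[(3E)-5-{[(2E)-3-(4-hydroxyphenyl)prop-2-enoyl]oxy}-4-methylpent-3-en-1-yl]-2,3,4,7-tetrahydrooxepine-2-carboxylic acid | C/C(=C\CCC1=CCC[C@@](CC(=O)c2cc(O)ccc2O)(C(=O)O)OC1)COC(=O)/C=C/c1ccc(O)cc1 | target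

**Count**

Total steps: 17. Longest linear sequence: 14 (steps 1–9 and 13–17, from (R)-malic acid).

**Steps most likely to fail**

Step 8 (silver-assisted ring expansion). After ionisation the oxocarbenium ion may be captured by the neighbouring amide or ester carbonyl, or lose a proton to a dienyl ether, faster than it adds methanol. The fallback closes the seven-membered ring by olefin metathesis instead; it sets out from 2 and returns at 19. Borane–dimethyl sulfide reduces the free acid of 2 to (2R,5R)-2-tert-butyl-5-(2-hydroxyethyl)-1,3-dioxolan-4-one F1, and 4-methoxybenzyl trichloroacetimidate with catalytic camphorsulfonic acid gives (2R,5R)-2-tert-butyl-5-{2-[(4-methoxybenzyl)oxy]ethyl}-1,3-dioxolan-4-one F2. Deprotonation with LiN(iPr)2 and alkylation with 4-iodobut-1-ene (THF/DMPU), again trans to tert-butyl, gives the (2R,5R)-5-(but-3-en-1-yl) dioxolanone F3. Sodium 2-(trimethylsilyl)ethoxide opens it to 2-(trimethylsilyl)ethyl (2R)-2-hydroxy-2-{2-[(4-methoxybenzyl)oxy]ethyl}hex-5-enoate F4, whose arm is now an ether and therefore stable to base. Williamson etherification (NaH, 2,3-dibromopropene, DMF) gives the 2-bromoallyl ether F5, and Negishi coupling with 18 (PdCl2(dppf)) gives the side-chain-bearing diene F6. Ring-closing metathesis with the second-generation Grubbs catalyst closes the oxepine PMB ether F7. DDQ frees the primary alcohol F8, which is oxidised without delay (TEMPO, PhI(OAc)2, aqueous MeCN) to the oxepine acetic acid F9, and amide formation as in step 4 gives 19.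

Step 15 (furan cycloaddition). The acid-sensitive methoxyfuran may oligomerise, or the reaction may stop at the open-chain conjugate adduct (alkenylation at furan C5) without closing the second bond. The fallback forms the same two bonds and the same ring with a symmetrical, more electron-rich diene; it sets out from 20 and returns at 24. 2,5-Bis(trimethylsilyloxy)furan F10 is prepared from succinic anhydride (Me3SiCl, Et3N, ZnCl2) and added to 20 in CH2Cl2. The 1,4-bis(trimethylsilyloxy)-7-oxanorbornadiene adduct F11 should lose hexamethyldisiloxane and give acylquinone 24 directly, which is reduced with Na2S2O4 as in the second half of step 16. This variant has no orientation issue and needs no demethylation.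

Step 16 (oxidative demethylation). The electrophilic acylquinone may take up water or react with the nearby alkenes before it is reduced, or the phenol may be over-oxidised. The fallback avoids the quinone by Lewis-acid ether cleavage; it sets out from 23 and returns at 25. BCl3 in CH2Cl2 at −78 °C, chelated between the ketone and the ortho methoxy group, should cleave only that methyl ether on short exposure (valid for the expected orientation of step 15). This fallback makes no new compound (F0).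

**Further compounds**

F1 | step 8 | (2R,5R)-2-tert-butyl-5-(2-hydroxyethyl)-1,3-dioxolan-4-one | CC(C)(C)[C@@H]1O[C@H](CCO)C(=O)O1
F2 | step 8 | (2R,5R)-2-tert-butyl-5-{2-[(4-methoxybenzyl)oxy]ethyl}-1,3-dioxolan-4-one | CC(C)(C)[C@@H]1O[C@H](CCOCc2ccc(OC)cc2)C(=O)O1
F3 | step 8 | (2R,5R)-5-(but-3-en-1-yl)-2-tert-butyl-5-{2-[(4-methoxybenzyl)oxy]ethyl}-1,3-dioxolan-4-one | CC(C)(C)[C@@H]1O[C@](CCC=C)(CCOCc2ccc(OC)cc2)C(=O)O1
F4 | step 8 | 2-(trimethylsilyl)ethyl (2R)-2-hydroxy-2-{2-[(4-methoxybenzyl)oxy]ethyl}hex-5-enoate | C=CCC[C@@](O)(CCOCc1ccc(OC)cc1)C(=O)OCC[Si](C)(C)C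
F5 | step 8 | 2-(trimethylsilyl)ethyl (2R)-2-[(2-bromoprop-2-en-1-yl)oxy]-2-{2-[(4-methoxybenzyl)oxy]ethyl}hex-5-enoate | C=CCC[C@@](OCC(Br)=C)(CCOCc1ccc(OC)cc1)C(=O)OCC[Si](C)(C)C
F6 | step 8 | 2-(trimethylsilyl)ethyl (2R)-2-{[(5E)-6-methyl-2-methylidene-7-{[(2E)-3-(4-TBSO-phenyl)prop-2-enoyl]oxy}hept-5-en-1-yl]oxy}-2-{2-[(4-methoxybenzyl)oxy]ethyl}hex-5-enoate | C=CCC[C@@](OCC(=C)CC/C=C(\C)COC(=O)/C=C/c1ccc(O[Si](C)(C)C(C)(C)C)cc1)(CCOCc1ccc(OC)cc1)C(=O)OCC[Si](C)(C)C
F7 | step 8 | 2-(trimethylsilyl)ethyl (2R)-6-[(3E)-5-{[(2E)-3-(4-TBSO-phenyl)prop-2-enoyl]oxy}-4-methylpent-3-en-1-yl]-2-{2-[(4-methoxybenzyl)oxy]ethyl}-2,3,4,7-tetrahydrooxepine-2-carboxylate | C/C(=C\CCC1=CCC[C@@](CCOCc2ccc(OC)cc2)(C(=O)OCC[Si](C)(C)C)OC1)COC(=O)/C=C/c1ccc(O[Si](C)(C)C(C)(C)C)cc1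
F8 | step 8 | 2-(trimethylsilyl)ethyl (2R)-6-[(3E)-5-{[(2E)-3-(4-TBSO-phenyl)prop-2-enoyl]oxy}-4-methylpent-3-en-1-yl]-2-(2-hydroxyethyl)-2,3,4,7-tetrahydrooxepine-2-carboxylate | C/C(=C\CCC1=CCC[C@@](CCO)(C(=O)OCC[Si](C)(C)C)OC1)COC(=O)/C=C/c1ccc(O[Si](C)(C)C(C)(C)C)cc1
F9 | step 8 | 2-[(2R)-6-[(3E)-5-{[(2E)-3-(4-TBSO-phenyl)prop-2-enoyl]oxy}-4-methylpent-3-en-1-yl]-2-{[2-(trimethylsilyl)ethoxy]carbonyl}-2,3,4,7-tetrahydrooxepin-2-yl]acetic acid | C/C(=C\CCC1=CCC[C@@](CC(=O)O)(C(=O)OCC[Si](C)(C)C)OC1)COC(=O)/C=C/c1ccc(O[Si](C)(C)C(C)(C)C)cc1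
F10 | step 15 | 2,5-bis(trimethylsilyloxy)furan | C[Si](C)(C)Oc1ccc(O[Si](C)(C)C)o1
F11 | step 15 | 1,4-bis(trimethylsilyloxy)-7-oxabicyclo[2.2.1]hepta-2,5-dien-2-yl ketone cycloadduct of 20 and F10 | C/C(=C\CCC1=CCC[C@@](CC(=O)C2=CC3(O[Si](C)(C)C)C=CC2(O[Si](C)(C)C)O3)(C(=O)OCC[Si](C)(C)C)OC1)COC(=O)/C=C/c1ccc(O[Si](C)(C)C(C)(C)C)cc1
F0 | step 16 | none | none
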